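The pyranone ring (ring C) is opened at C3–C4 and O1–C2. This treats the C4 ketone, the C3 methylene and the oxygen-bearing C2 as a masked 1,3-diketone on the salicyloyl unit O1–C8a–C4a–C4 of ring A. A [Cp*RhCl2]2-catalysed annulation couples the formyl C–H bond of 2-hydroxy-3,6-dimethoxybenzaldehyde with the ylide carbon of a keto sulfoxonium ylide that already carries the whole (Z)-alkenyl chain. The diketone so formed closes onto the phenol in the same flask to give the chromone. An asymmetric CuH conjugate reduction then sets C2 as (R), and oxidative demethylation with reductive work-up frees the 5,8-hydroquinone.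

Key step: step 3

Assumption: 2,5-dimethoxyphenol and methyl (Z)-octadec-13-enoate are taken as purchasable, and (S)-DTBM-SEGPHOS–CuH is taken to deliver hydride to the Si face of C2 of chromone 6; if a trial shows the opposite sense, the (R)-ligand is used with no other change.

Step 1
Reactants: 1 2,5-dimethoxyphenol
Product: 2 2-hydroxy-3,6-dimethoxybenzaldehyde
Conditions: MgCl2 (1.5 equiv), Et3N (3.75 equiv), paraformaldehyde (6 equiv), MeCN, reflux; 1 M HCl work-up
Reagents that add atoms: paraformaldehyde (as formaldehyde), C=O
Why: Magnesium-phenoxide-directed ortho-formylation (Casnati–Skattebøl reaction) should deliver formaldehyde only to the single free ortho carbon of 1, and a second formaldehyde oxidises the benzylic alkoxide to the aldehyde by hydride transfer.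

Step 2
Reactants: 3 methyl (Z)-octadec-13-enoate
Product: 4 (Z)-1-[dimethyl(oxo)-λ6-sulfanylidene]nonadec-14-en-2-one
Conditions: Me3S(O)I (3 equiv), KOtBu (3 equiv), THF, reflux, 2 h; then 3, THF, reflux
Reagents that add atoms: trimethylsulfoxonium iodide, C[S+](C)(C)=O.[I-]
Why: Acylation of dimethylsulfoxonium methylide (Corey–Chaykovsky reagent) by the methyl ester, followed by deprotonation by excess ylide, should give the stabilised keto ylide, and the isolated Z-alkene is no acceptor for the ylide.

Step 3
Reactants: 2 2-hydroxy-3,6-dimethoxybenzaldehyde and 4 (Z)-1-[dimethyl(oxo)-λ6-sulfanylidene]nonadec-14-en-2-one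
Product: 6 2-[(Z)-heptadec-12-en-1-yl]-5,8-dimethoxy-4H-chromen-4-one, via diketone 5 (not isolated)
Conditions: [Cp*RhCl2]2 (2.5 mol %), AgSbF6 (10 mol %), PivOH (1 equiv), ClCH2CH2Cl, 80 °C; then TsOH·H2O (10 mol %), 80 °C
Reagents that add atoms: none
Why: The phenoxide of 2 binds the cationic Cp*Rh fragment (trivalent rhodium) and directs carboxylate-assisted metalation of the formyl C–H bond to a five-membered acyl rhodacycle; ylide 4 then binds through carbon, loses dimethyl sulfoxide to give a rhodium carbene, and migratory insertion of the acyl group followed by protodemetalation forms the C3–C4 bond of diketone 5. The acid in the flask then drives attack of the phenol oxygen on the chain ketone (6-exo-trig hemiketalisation) and loss of water, which forms the O1–C2 bond and the aromatic pyranone of 6. The closest known reaction type is the Cp*Rh-catalysed formyl C–H acylmethylation and annulation of salicylaldehydes with sulfoxonium ylides to chromones. No stereocenter is formed, since C2 is still trigonal in 6. The step needs formyl over aryl C–H activation, which is secured because the phenol is the only directing group and has no C–H bond ortho to it. It also needs a single mode of ring closure, which is secured because the future 5- and 8-oxygens are methyl ethers and only the future O1 is a free hydroxyl; the remote Z-alkene offers the catalyst no handle.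

Step 4
Reactants: 6 2-[(Z)-heptadec-12-en-1-yl]-5,8-dimethoxy-4H-chromen-4-one
Product: 8 (R)-2-[(Z)-heptadec-12-en-1-yl]-5,8-dimethoxychroman-4-one, via silyl enol ether 7 (not isolated)
Conditions: Cu(OAc)2·H2O (5 mol %), (S)-DTBM-SEGPHOS (5.5 mol %), (EtO)2MeSiH (3 equiv), toluene, 0 °C to room temperature; then 1 M HCl, THF, 0 °C
Reagents that add atoms: none
Why: Ligand-controlled asymmetric 1,4-hydrocupration of the vinylogous ester (CuH conjugate reduction) should deliver hydride to the Si face of C2 and set (R), the copper enolate is silylated to 7 so that neither over-reduction nor ring opening can follow, and the isolated alkene is inert to CuH.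

Step 5
Reactants: 8 (R)-2-[(Z)-heptadec-12-en-1-yl]-5,8-dimethoxychroman-4-one
Product: 10 (R)-2-[(Z)-heptadec-12-en-1-yl]-5,8-dihydroxychroman-4-one, via quinone 9 (not isolated)
Conditions: (NH4)2Ce(NO3)6 (2.5 equiv), MeCN/H2O 2:1, 0 °C, 15 min; then EtOAc, saturated aqueous Na2S2O4, room temperature, under argon
Reagents that add atoms: water, O
Why: Oxidative demethylation of the para-dimethoxyarene by tetravalent cerium (two one-electron oxidations, ipso attack of water, loss of two methanol) should give quinone 9 under base-free conditions that leave C2 and the Z-alkene untouched, and dithionite reduction of the quinone then gives the hydroquinone.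

Compound list
1 | 2,5-dimethoxyphenol | COc1ccc(OC)c(O)c1 | starting material
2 | 2-hydroxy-3,6-dimethoxybenzaldehyde | COc1ccc(OC)c(O)c1C=O | intermediate
3 | methyl (Z)-octadec-13-enoate | CCCC/C=C\CCCCCCCCCCCC(=O)OC | starting material
4 | (Z)-1-[dimethyl(oxo)-λ6-sulfanylidene]nonadec-14-en-2-one | CCCC/C=C\CCCCCCCCCCCC(=O)C=S(C)(C)=O | intermediate
5 | (Z)-1-(2-hydroxy-3,6-dimethoxyphenyl)icos-15-ene-1,3-dione | CCCC/C=C\CCCCCCCCCCCC(=O)CC(=O)c1c(O)c(OC)ccc1OC | intermediate
6 | 2-[(Z)-heptadec-12-en-1-yl]-5,8-dimethoxy-4H-chromen-4-one | CCCC/C=C\CCCCCCCCCCCc1cc(=O)c2c(OC)ccc(OC)c2o1 | intermediate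
7 | (R)-diethoxy(methyl)silyl enol ether of 8, i.e. (R)-4-[diethoxy(methyl)silyloxy]-2-[(Z)-heptadec-12-en-1-yl]-5,8-dimethoxy-2H-chromene | CCCC/C=C\CCCCCCCCCCC[C@@H]1C=C(O[Si](C)(OCC)OCC)c2c(OC)ccc(OC)c2O1 | intermediate
8 | (R)-2-[(Z)-heptadec-12-en-1-yl]-5,8-dimethoxychroman-4-one | CCCC/C=C\CCCCCCCCCCC[C@@H]1CC(=O)c2c(OC)ccc(OC)c2O1 | intermediate
9 | (R)-2-[(Z)-heptadec-12-en-1-yl]-2,3-dihydro-4H-chromene-4,5,8-trione | CCCC/C=C\CCCCCCCCCCC[C@@H]1CC(=O)C2=C(O1)C(=O)C=CC2=O | intermediate
10 | (R)-2-[(Z)-heptadec-12-en-1-yl]-5,8-dihydroxychroman-4-one | CCCC/C=C\CCCCCCCCCCC[C@@H]1CC(=O)c2c(O)ccc(O)c2O1 | target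

Total step count: 5. Longest linear sequence: 4 steps (step 1 or step 2, then steps 3, 4 and 5).

Steps most likely to fail

Step 3. Metalation of the formyl C–H bond may be slow because the aldehyde is flanked by the 6-methoxy group, the chelating diketone or chromone may sequester the catalyst, and the ylide may decompose by protonolysis before it is captured. The fallback sets out from 2 and comes back at 6 by a classical Claisen route. Addition of MeMgBr (3 equiv, THF, 0 °C) to 2 should give the benzylic alcohol racemic 1-(2-hydroxy-3,6-dimethoxyphenyl)ethan-1-ol F1 after aqueous work-up. Oxidation of F1 with MnO2 (CH2Cl2, room temperature) should give the acetophenone 1-(2-hydroxy-3,6-dimethoxyphenyl)ethan-1-one F2 in turn. Crossed Claisen condensation of the dianion of F2 (LiN(SiMe3)2, 3 equiv, THF, −78 to 0 °C) with ester 3 should give diketone 5, and TsOH in toluene at reflux should close it to 6.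

Step 4. Facial discrimination at a C2 that carries only an unbranched chain may be poor, 1,2-reduction of the carbonyl may compete, and the 5-methoxy group may slow hydrocupration. The fallback sets out from 6 and comes back at 8 by non-selective reduction and resolution. LiBH(s-Bu)3 (THF, −78 °C) should give racemic 2-[(Z)-heptadec-12-en-1-yl]-5,8-dimethoxychroman-4-one F3 by 1,4-hydride addition. Preparative chromatography of F3 on an amylose tris(3,5-dimethylphenylcarbamate) phase should separate 8 from its enantiomer (S)-2-[(Z)-heptadec-12-en-1-yl]-5,8-dimethoxychroman-4-one F4 on scale. F4 is equilibrated back to F3 with catalytic DBU through reversible opening of ring C and recycled.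

Step 5. The transient acylquinone may tautomerise with loss of the C2 stereocenter, water may attack C8a and open ring C, and the hydroquinone may re-oxidise in air. The fallback sets out from 8 and comes back at 10 by stepwise Lewis-acid ether cleavage. BCl3 (CH2Cl2, −78 to 0 °C) should remove the 5-O-methyl group of 8 through the chelate with the C4 carbonyl and give (R)-2-[(Z)-heptadec-12-en-1-yl]-5-hydroxy-8-methoxychroman-4-one F5 as the chelated phenol. BBr3 (CH2Cl2, −78 to −20 °C, short contact time) should then remove the 8-O-methyl group of F5 and give 10.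

Further compounds
F1 | step 3 | racemic 1-(2-hydroxy-3,6-dimethoxyphenyl)ethan-1-ol | CC(O)c1c(O)c(OC)ccc1OC
F2 | step 3 | 1-(2-hydroxy-3,6-dimethoxyphenyl)ethan-1-one | CC(=O)c1c(O)c(OC)ccc1OC
F3 | step 4 | racemic 2-[(Z)-heptadec-12-en-1-yl]-5,8-dimethoxychroman-4-one | CCCC/C=C\CCCCCCCCCCCC1CC(=O)c2c(OC)ccc(OC)c2O1
F4 | step 4 | (S)-2-[(Z)-heptadec-12-en-1-yl]-5,8-dimethoxychroman-4-one | CCCC/C=C\CCCCCCCCCCC[C@H]1CC(=O)c2c(OC)ccc(OC)c2O1
F5 | step 5 | (R)-2-[(Z)-heptadec-12-en-1-yl]-5-hydroxy-8-methoxychroman-4-one | CCCC/C=C\CCCCCCCCCCC[C@@H]1CC(=O)c2c(O)ccc(OC)c2O1
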